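The constant to watch is g: the rate of making left-handed product divided by c(left-handed substrate) times c(partner), at the catalyst charge of both earlier runs.

common to all: left-handed substrate 0.30 M; right-handed substrate 0.30 M; catalyst 30 mM

| flask | partner | remark |
|---|---|---|
| Sunday's | 0.60 M | run made earlier |
| Thursday's | 1.4 M | run made earlier |
| flask | 0.900 M |  |

| run | time / h | left-handed product / % | left-handed substrate / % |
|---|---|---|---|
| Sunday's | 0.500 | 7.0 | 45.0 |
| Sunday's | 1.50 | 9.5 | 39.6 |
| Sunday's | 3.00 | 14.4 | 36.7 |
| Sunday's | 4.00 | 16.5 | 36.1 |
| Sunday's | 6.00 | 19.7 | 33.9 |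
| Sunday's | 8.00 | 22.7 | 31.8 |
| Thursday's | 1.33 | 22.0 | 32.1 |
| Thursday's | 2.50 | 26.4 | 26.2 |
| Thursday's | 4.00 | 31.1 | 23.8 |
| Thursday's | 5.00 | 33.8 | 21.0 |
| Thursday's | 6.00 | 37.6 | 20.7 |
| Thursday's | 8.00 | 41.4 | 18.9 |

(standard deviation of a reading: 1 percentage point)

- catalyst is single-handed; left-handed substrate and right-handed substrate are mirror images of each other, charged as a racemate, each of them at the stated concentration
- the numbers in the tables scatter with a standard deviation of 1 percentage point
- no earlier run changes the charge of catalyst; that part of a forecast is a guess

1. factor on the rate of making left-handed product when 10 % of the left-handed substrate and right-handed substrate together are converted if catalyst is charged twice over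
2. factor on the rate when 10 % of the left-handed substrate and right-handed substrate together are converted if catalyst is charged at 6.0 mM instead

I read g in two ways. By the clock, from 4.00 h to 8.00 h, Sunday's run gives 0.0946 M⁻¹ h⁻¹ and Thursday's run gives 0.102 M⁻¹ h⁻¹, with 1.4 M of partner against 0.60 M, so these two agree. By product made, they part: Thursday's run, over its first 1.33 h, up to 22.0 % of product, gives 0.302 M⁻¹ h⁻¹, which is more than Sunday's late value over about the same product. So the count by product cheats, and in these runs g falls with the clock. Sunday's first 0.500 h gives 0.509 M⁻¹ h⁻¹.

With charged concentrations, the flask reaches 10 % between 0.437 h and 0.736 h, so I take Thursday's early mean as g at that moment. I carry 0.325, the share left: late g over g at the flask's moment of 10 %. I assume that the rate follows the catalyst charge, which is a guess, and that concentrations match at equal conversion. At 6.0 mM the moment comes near 11.3 h, later than 4.00 h, so I expect 0.0651. With the charge doubled, the moment comes by 0.368 h, inside Sunday's first 0.500 h, so I expect 3.37.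

The forecast, which reads the fall as “catalyst decaying in time to a less active form”, gives 5.5 and 0.11, both higher than mine.

The flask gives 3.02 for the doubled charge and 0.0838 at 6.0 mM.

    partner + catalyst + left-handed substrate → catalyst + left-handed product (k = 19.0 M⁻² h⁻¹)
    partner + catalyst + right-handed substrate → catalyst + right-handed product (k = 0.803 M⁻² h⁻¹)
    catalyst ⇌ dormant form (K = 4.29, k = 1.37 h⁻¹)
    left-handed substrate ⇌ right-handed substrate (k = 0.0791 h⁻¹)

It reaches 10 % at 0.617 h. Catalyst stands at 33.9 % of its charge after 1.00 h and 18.9 % after 5.00 h, the rest being the dormant form, an off-cycle state. My share left of 0.325 gave 0.0651 at 6.0 mM, and the flask's figure is 1.29 times that. Divided by the catalyst factor, 0.0838 puts the share left at 0.419. For the doubled charge, 3.02 leaves a factor of 1.51 on g at its moment, so counted from that moment the share left is 0.278.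

The numbers in the tables come from a simulation for an exercise; noise was put on by code.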